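**Retrosynthetic overview**

- Ring A is numbered C1 (OH), C2 (O-aryl), C3–C5 (Br), C6 (H); ring B is the 2-bromophenyl group. The strategy rests on two features of ring A: the C6–C1(OH)–C2(OAr) segment is a ketone carbonyl between two α-carbons, and C4, para to the C1 oxygen and in the middle of the Br3 block, can be carried as a nitro group.
- Late stage: target ⇐ O-methyl ether; C4–Br ⇐ C4–NH2 (Sandmeyer); C3–Br and C5–Br ⇐ bromination ortho to that NH2; NH2 ⇐ NO2.
- Key disconnection: bonds C2–C3 and C5–C6 of ring A, giving 1-(2-bromophenoxy)propan-2-one (C6, C1, C2) and nitromalonaldehyde (C3, C4, C5) as partners of a [3+3] double aldol benzannulation.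
- The aryloxy ketone ⇐ 2-bromophenol + chloroacetone, so the O–C2 bond of the diaryl ether is made as an alkyl ether bond before ring A exists.
- Ring order: ring B is bought; ring A is the only ring formed (step 2).

Key step: step 2

Remark on the chemistry: the target has no stereocentre and no configurationally stable axis, so it is achiral and "single enantiomer" needs no stereocontrol. Sodium nitromalonaldehyde 4 is used as the commercial monohydrate; it is impact-sensitive and is dissolved without grinding or heating.

**Route**

Step 1
Reactants: 1 2-bromophenol; 2 chloroacetone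
Product: 3 1-(2-bromophenoxy)propan-2-one
Conditions: K2CO3 (1.5 equiv), KI (cat.), acetone, reflux
Reagents that add atoms: none
Why: Williamson ether synthesis, in which the phenoxide of 1 displaces chloride from the activated α-chloroketone by SN2 (iodide catalysis) while the aryl bromide is inert.

Step 2
Reactants: 3 1-(2-bromophenoxy)propan-2-one; 4 sodium nitromalonaldehyde (monohydrate)
Product: 7 2-(2-bromophenoxy)-4-nitrophenol, via open-chain nitronate sodium salt 5 (not isolated), via sodium 2-(2-bromophenoxy)-4-nitrophenolate 6 (not isolated)
Conditions: NaOH (1 equiv), H2O/EtOH, 0–5 °C → rt, 3–5 d; then aq HCl to pH 2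
Reagents that add atoms: none
Why: Hydroxide forms the enolate of 3, which adds to one formyl carbon of 4 and loses water to give the open-chain nitronate 5 (new bond C2–C3); the methyl carbon then enolises and attacks the remaining formyl carbon (new bond C5–C6), and a second dehydration with loss of the C4 proton aromatises the 4-nitrocyclohexadienone to phenolate 6, which acid converts into 7. The closest known reaction type is the condensation of sodium nitromalonaldehyde with ketones that have two enolisable α-carbons to give para-nitrophenols, a [3+3] double aldol benzannulation. Ring A is closed by an intramolecular aldol in the 6-(enolendo)-exo-trig mode, which is a favoured closure. No stereocentre is formed. The step needs chemoselectivity for cross-condensation over self-condensation of the ketone, and this is supplied by the highly electrophilic dialdehyde, whose own stabilised anion is not nucleophilic at carbon; the regiochemistry cannot go astray because the three-carbon unit is symmetrical and both α-carbons of the ketone must be used, so either order of the two aldol events converges on 7. A long reaction time at low temperature is planned because the ring-closing aldol must occur on a formyl group that is part of a delocalised nitro-enolate.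

Step 3
Reactants: 7 2-(2-bromophenoxy)-4-nitrophenol
Product: 8 2-(2-bromophenoxy)-1-methoxy-4-nitrobenzene
Conditions: MeI (1.5 equiv), K2CO3 (2 equiv), DMF, rt
Reagents that add atoms: iodomethane, CI
Why: Williamson O-methylation of the acidic 4-nitrophenol by SN2; the methyl ether keeps the later aminophenol stage from being oxidised to a quinone imine during bromination.

Step 4
Reactants: 8 2-(2-bromophenoxy)-1-methoxy-4-nitrobenzene
Product: 9 3-(2-bromophenoxy)-4-methoxyaniline
Conditions: Fe powder, AcOH, EtOH/H2O, 70 °C
Reagents that add atoms: none
Why: Béchamp-type reduction by iron in acetic acid should reduce the nitro group to the amine by stepwise electron transfer without hydrogenolysis of the aryl C–Br bond, which catalytic hydrogenation would endanger.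

Step 5
Reactants: 9 3-(2-bromophenoxy)-4-methoxyaniline
Product: 10 2,6-dibromo-3-(2-bromophenoxy)-4-methoxyaniline
Conditions: NBS (2.05 equiv), MeCN, −10 °C → rt, dark
Reagents that add atoms: N-bromosuccinimide, O=C1CCC(=O)N1Br
Why: Electrophilic aromatic bromination; the amino group is the strongest donor on ring A and its para position is blocked by the methoxy group, so two equivalents of NBS should enter at both ortho positions (C3 and C5 of the target) and leave C6 and the deactivated ring B untouched.

Step 6
Reactants: 10 2,6-dibromo-3-(2-bromophenoxy)-4-methoxyaniline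
Product: 12 1,2,3-tribromo-4-(2-bromophenoxy)-5-methoxybenzene, via arenediazonium bromide 11 (not isolated)
Conditions: t-BuONO (1.5 equiv), CuBr2 (1.2 equiv), MeCN, 0 → 60 °C
Reagents that add atoms: copper(II) bromide, Br[Cu]Br; tert-butyl nitrite, CC(C)(C)ON=O (nitrogen of intermediate 11)
Why: Sandmeyer bromination under aprotic conditions, in which the alkyl nitrite diazotises the weakly basic 2,6-dibromoaniline and copper bromide mediates electron transfer to diazonium ion 11, loss of dinitrogen and bromine transfer to the aryl radical at C4.

Step 7
Reactants: 12 1,2,3-tribromo-4-(2-bromophenoxy)-5-methoxybenzene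
Product: 13 3,4,5-tribromo-2-(2-bromophenoxy)phenol
Conditions: BBr3 (3 equiv), CH2Cl2, −78 °C → rt; then H2O
Reagents that add atoms: none
Why: Lewis acid ether cleavage, in which boron tribromide coordinates the methoxy oxygen and bromide attacks the methyl carbon by SN2, so only the alkyl–oxygen bond breaks and the diaryl ether and the four aryl bromides remain.

**Compound list**

1 | 2-bromophenol | Oc1ccccc1Br | starting material
2 | chloroacetone | CC(=O)CCl | starting material
3 | 1-(2-bromophenoxy)propan-2-one | CC(=O)COc1ccccc1Br | intermediate
4 | sodium nitromalonaldehyde (used as monohydrate) | O=CC(=C[O-])[N+](=O)[O-].[Na+] | starting material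
5 | sodium nitronate of (3E)-4-(2-bromophenoxy)-2-nitro-5-oxohex-3-enal | CC(=O)/C(Oc1ccccc1Br)=C\C(C=O)=[N+]([O-])[O-].[Na+] | intermediate (not isolated)
6 | sodium 2-(2-bromophenoxy)-4-nitrophenolate | [O-]c1ccc([N+](=O)[O-])cc1Oc1ccccc1Br.[Na+] | intermediate (not isolated)
7 | 2-(2-bromophenoxy)-4-nitrophenol | Oc1ccc([N+](=O)[O-])cc1Oc1ccccc1Br | intermediate
8 | 2-(2-bromophenoxy)-1-methoxy-4-nitrobenzene | COc1ccc([N+](=O)[O-])cc1Oc1ccccc1Br | intermediate
9 | 3-(2-bromophenoxy)-4-methoxyaniline | COc1ccc(N)cc1Oc1ccccc1Br | intermediate
10 | 2,6-dibromo-3-(2-bromophenoxy)-4-methoxyaniline | COc1cc(Br)c(N)c(Br)c1Oc1ccccc1Br | intermediate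
11 | 2,6-dibromo-3-(2-bromophenoxy)-4-methoxybenzenediazonium bromide | COc1cc(Br)c([N+]#N)c(Br)c1Oc1ccccc1Br.[Br-] | intermediate (not isolated)
12 | 1,2,3-tribromo-4-(2-bromophenoxy)-5-methoxybenzene | COc1cc(Br)c(Br)c(Br)c1Oc1ccccc1Br | intermediate
13 | 3,4,5-tribromo-2-(2-bromophenoxy)phenol | Oc1cc(Br)c(Br)c(Br)c1Oc1ccccc1Br | target

**Step count**

Total steps: 7. Longest linear sequence: 7 steps (1 → 13).

**Steps most likely to fail**

1. Step 2 (benzannulation). The ring-closing aldol on the delocalised nitro-enolate may be slow, so that self-condensation of the aryloxy ketone and base-induced decomposition of the nitromalonaldehyde salt take over and conversion to the nitrophenol stays low. Fallback: ring A is then bought complete and the diaryl ether bond is made by copper-mediated oxidative C–O coupling instead. Setting out from 1, a Chan–Lam O-arylation with commercial (2-methoxy-5-nitrophenyl)boronic acid, COc1ccc(cc1B(O)O)[N+](=O)[O-] (Cu(OAc)2, pyridine, 4 Å molecular sieves, air, CH2Cl2, rt), which tolerates the aryl bromide, should give 8 directly. The route is rejoined at 8 and step 3 is dropped. This fallback makes no compound beyond the compound list (F0).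

2. Step 6 (Sandmeyer). Diazotisation of the weakly basic, doubly ortho-blocked amine may be incomplete, and the aryl radical may abstract hydrogen or be trapped by solvent before bromine transfer. Fallback: the C4 bromine is then introduced by an ionic iododediazoniation followed by halogen–metal exchange. Setting out from 10, diazotisation with NaNO2 in H2SO4/AcOH at 0–10 °C should give 2,6-dibromo-3-(2-bromophenoxy)-4-methoxybenzenediazonium hydrogen sulfate F1. This is poured into aqueous KI, where copper-free iodide substitution should give 1,3-dibromo-4-(2-bromophenoxy)-2-iodo-5-methoxybenzene F2. Selective iodine–magnesium exchange with i-PrMgCl·LiCl in THF at −40 °C (iodide exchanges far faster than the bromides) should give [2,6-dibromo-3-(2-bromophenoxy)-4-methoxyphenyl]magnesium chloride F3. It is kept cold to avoid aryne formation and quenched with 1,2-dibromotetrachloroethane to return to the route at 12.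

3. Step 5 (dibromination). The electron-rich p-anisidine ring may be oxidised by the brominating agent towards quinone imines, and bromination may run on beyond two equivalents at C6 or on ring B. Fallback: the phenol is then carried as an electron-poor sulfonate ester instead of the methyl ether, which lowers the oxidation tendency of the aminoarene and deactivates C6. Setting out from 7, MsCl/Et3N in CH2Cl2 should give 2-(2-bromophenoxy)-4-nitrophenyl methanesulfonate F4. Fe/AcOH reduction should give 4-amino-2-(2-bromophenoxy)phenyl methanesulfonate F5. NBS (2 equiv) in MeCN should give 4-amino-3,5-dibromo-2-(2-bromophenoxy)phenyl methanesulfonate F6. t-BuONO/CuBr2 in MeCN should pass through 2,6-dibromo-3-(2-bromophenoxy)-4-(methanesulfonyloxy)benzenediazonium bromide F7 to 3,4,5-tribromo-2-(2-bromophenoxy)phenyl methanesulfonate F8. Hydrolysis of the sulfonate with NaOH in MeOH/THF/H2O at 60 °C and acidification returns to the route at 13, replacing steps 3–7.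

**Further compounds**

F0 | step 2 | none | none
F1 | step 6 | 2,6-dibromo-3-(2-bromophenoxy)-4-methoxybenzenediazonium hydrogen sulfate | COc1cc(Br)c([N+]#N)c(Br)c1Oc1ccccc1Br.OS(=O)(=O)[O-]
F2 | step 6 | 1,3-dibromo-4-(2-bromophenoxy)-2-iodo-5-methoxybenzene | COc1cc(Br)c(I)c(Br)c1Oc1ccccc1Br
F3 | step 6 | [2,6-dibromo-3-(2-bromophenoxy)-4-methoxyphenyl]magnesium chloride | COc1cc(Br)c([Mg]Cl)c(Br)c1Oc1ccccc1Br
F4 | step 5 | 2-(2-bromophenoxy)-4-nitrophenyl methanesulfonate | CS(=O)(=O)Oc1ccc([N+](=O)[O-])cc1Oc1ccccc1Br
F5 | step 5 | 4-amino-2-(2-bromophenoxy)phenyl methanesulfonate | CS(=O)(=O)Oc1ccc(N)cc1Oc1ccccc1Br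
F6 | step 5 | 4-amino-3,5-dibromo-2-(2-bromophenoxy)phenyl methanesulfonate | CS(=O)(=O)Oc1cc(Br)c(N)c(Br)c1Oc1ccccc1Br
F7 | step 5 | 2,6-dibromo-3-(2-bromophenoxy)-4-(methanesulfonyloxy)benzenediazonium bromide | CS(=O)(=O)Oc1cc(Br)c([N+]#N)c(Br)c1Oc1ccccc1Br.[Br-]
F8 | step 5 | 3,4,5-tribromo-2-(2-bromophenoxy)phenyl methanesulfonate | CS(=O)(=O)Oc1cc(Br)c(Br)c(Br)c1Oc1ccccc1Br
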